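A small charge of initiator, 8.1 mM, stands in this flask beside substrate and partner.

| setting | Saturday's | Tuesday's | flask |
|---|---|---|---|
| substrate | 1.5 M | 1.5 M | 1.5 M |
| partner | 1.95 M | 1.95 M | 1.95 M |
| initiator | 4 mM | 16 mM | 8.1 mM |
| remark | run made earlier | run made earlier |  |
| time |  |  | 3.0 min |

- Saturday's (time / min: substrate / %, target / %, over-reaction product / %): 0.250: 95.4, 2.3, 0.1; 0.667: 87.0, 6.8, 0.4; 1.33: 75.6, 12.2, 2.8; 2.00: 65.9, 16.4, 4.6; 3.00: 53.2, 20.7, 8.4; 4.00: 43.4, 24.9, 13.0
- Tuesday's (time / min: substrate / %, target / %, over-reaction product / %): 0.667: 75.8, 13.6, 1.4; 1.33: 56.3, 23.4, 4.3; 2.00: 42.5, 30.8, 7.7; 2.50: 34.4, 34.8, 10.8; 3.00: 28.2, 38.4, 13.8; 4.00: 18.8, 42.6, 19.0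

(each reading ± 0.3 percentage points)

- which holds at 3.0 min: what has brought the reaction to rest, or that it has not come to rest (the partner has run out first / it is still moving / all of the substrate has reacted)
- part of the substrate gone at 3.0 min
- the target standing at 3.0 min, as a percentage of the substrate charged
- the over-reaction product standing at 3.0 min, as a percentage of the substrate charged
- amount of target if the flask were left three thousand times as long, in percent of the substrate charged

- the reaction counts as stopped when no species that holds the substrate changes by six tenths of a point or more over the second half of the time
- what has gone from substrate into another species counts as reacted, even if it can come back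

Partner is never read, so I keep its account by hand. I take each target, P, to cost one partner, and each over-reaction product, O, to cost one more on top of the target it came from. The bill is therefore P + 2O. It is paid from the purse, the partner charged per substrate charged, 130%.

Tuesday's run at 3.00 min has a bill of 66.0%. That leaves 64.0%, with substrate 28.2% still standing. This flask has less initiator, so I expect it to be still moving at 3.0 min.

For the long time, suppose the whole substrate charge became target first. That leaves a spare 30.0% of partner, which makes as much O, and target ends at 70.0%. So although substrate is the smaller charge, partner, with its two claims, can become the limiting reagent.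

The weak link is that O does not wait. Between 3.00 min and 4.00 min in Tuesday's run, O takes 55.3% of the new P + O, as far as these readings show. Tuesday's last bill leaves 49.4%. If Tuesday's run kept that share, its purse would pay for 31.8% more turnover, and its target would stop near 56.8%. This flask has the same partner charge and the same substrate charge, so I commit to that estimate for this flask too.

The forecast says it is still moving, with 59.1% gone, target 28.7%, over-reaction product 11% and 56% at the long time. Its ground is “Long-term, partner (130%) limits.”

In the flask, it is still moving, with 59.5% gone, target 28.7%, over-reaction product 11.3% and 32.5% at the long time.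

    initiator → 2 initiating radical (k = 0.0150 min⁻¹)
    substrate + initiating radical → capped initiator + first chain carrier (k = 5.40 × 10⁵ L mol⁻¹ s⁻¹)
    partner + first chain carrier → target + second chain carrier (k = 12000 L mol⁻¹ s⁻¹)
    substrate + second chain carrier → by-product + first chain carrier (k = 4.20 × 10⁵ L mol⁻¹ s⁻¹)
    2 first chain carrier → ended chains A (k = 6.00 × 10⁷ L mol⁻¹ s⁻¹)
    2 second chain carrier → ended chains B (k = 3.00 × 10⁸ L mol⁻¹ s⁻¹)
    partner + target → over-reaction product (k = 0.150 L mol⁻¹ min⁻¹)
    substrate + target → side product (k = 0.00990 L mol⁻¹ min⁻¹)
    substrate + by-product ⇌ idle adduct, settled at all times (K = 1.40 L mol⁻¹)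

The forecast and the flask part on the long target, 56% against 32.5%. In this flask at 3.0 min, the bill of 51.3% leaves 78.7%, and the partner standing is 78.3% of the substrate charge. The same flask read at 12.0 min holds target 41.9% and over-reaction product 37.5%. Its bill is 117%, which leaves 13.1%, and its partner stands at 9.12% of its own charge, or 11.9% of the substrate charge. That bill omits side product, which counts as two, so the 2.52% of side product in the flask at that time holds 1.26% of target that paid for its partner, and the two accounts differ by 1.3 percentage points.

The runs were generated by integration with made-up constants, noise included.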